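## The problem

Target numbering used throughout: the trione ring is C-1 to C-6 (carbonyls C-2, C-4, C-6); C-7 is the CMe2 on C-5, C-8 the bridge methine, C-9 the CH2 on C-1, C-10 the CH2 between C-8 and C-11; the cyclopentane is C-3, C-11, C-12 (CMe2), C-13, C-14.

The target is a cage on a cyclohexane-1,3,5-trione ring whose three sp3 carbons are all quaternary: C-1 bears the (E)-geranyl chain, C-5 the 2-methylpropanoyl group, and C-3 is a spiro carbon shared with the cyclopentane. C-5 and C-1 are tied by the bridge C-7–C-8–C-9, and C-8 is tied through C-10 to the cyclopentane methine C-11. As a result C-1, C-2, C-3, C-11, C-10, C-8 and C-9 form a cycloheptanone fused to the cyclopentane along C-3–C-11. There are five stereocentres (1R,3S,5S,8R,11R) but only two independent elements: C-1, C-3, C-5 and C-8 are locked to one another by the cage, and C-11 is the one free centre. Which cage enantiomer can close onto a given C-11 is decided by the configuration of C-8 relative to C-11, so this relation must be set before the cage is closed. The ring has no enolisable position, so every ring C–CO bond is open to retro-Claisen cleavage by nucleophiles; C-5 sits between the quaternary C-7 and three acyl carbons; and the geranyl diene tolerates neither hydrogenation nor strong acid. The enabling feature is the cycloheptanone: its carbonyl C-2 lies between C-1 and C-3, and C-9, C-8, C-10, C-11 can be a diene. That is the imprint of an oxyallyl cation (C-1–C-2–C-3) adding to a diene tethered through C-14, C-13 and C-12.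

## Retrosynthesis

**24 from 23.** No catalyst is known that controls the enantiofacial course of an intramolecular oxyallyl (4+3) cycloaddition of a simple chloromethyl ketone. The route is therefore run racemic and the racemate 23 is resolved. The resolution is placed at the end because every intermediate after the cycloaddition carries an epimerisable ketone α-carbon, and 23 is the first rigid, stereochemically uniform compound.

**23 from 22.** The 2-methylpropanoyl group is unmasked from its silyl enol ether. A C-5 that carried a free ketone besides its ester groups would leave as a doubly stabilised carbanion from any tetrahedral intermediate formed at those esters, so an attacking enolate would transfer an acyl group instead of closing a ring. The masked form removes that path and costs one fluoride step.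

**22 from 21.** The C-3–C-4 bond is cut (Claisen acylation of the C-3 enolate by the remaining ester). In 21 the ester is already held over C-3 by the bicycle, so the six-membered trione ring and the spiro centre can form in one way only. This closure has no thermodynamic sink and must be run under kinetic control.

**21 from 18 and 19, through 20.** The C-1–geranyl bond and the C-1–C-6 bond are cut. Closing the ring first at the C-1 methylene gives a β-diketone 20 that is deprotonated by the methoxide it releases, so this Claisen step is driven. Geranyl bromide 19 then enters at a doubly activated carbon, with no regiochemical question. The other order (alkylate first) would leave both ring closures without a driving force.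

**18 from 17.** The C-8–H bond is cut (hydrogenation of the C-8=C-10 alkene). It must precede geranyl, and it sets C-8 relative to C-11.

**17 from 15, through 16.** The key cut: C-3–C-11 and C-1–C-9. The chloromethyl ketone 15 gives the oxyallyl cation 16, which adds across the tethered (E)-diene. Two rings, two C–C bonds and the free stereocentre arise at once, and every skeletal carbon of the cage is then in place. Compound 15 is acyclic and has no stereocentre.

**15 from 14.** The C-1–C-2 bond is cut: chloromethyllithium adds to the Weinreb amide of 14. The base-sensitive chloromethyl ketone is thus made in the last step before it is used.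

**14 from 11 and 12, through 13.** The C-5–acyl bond is cut. Acylation is done here because 11 contains no other ketone, so the new ketone of 13 can be converted selectively into its silyl enol ether.

**11 from 9 (through 10), and 9 from 4 and 8.** The diene is cut at C-10–C-11. Allylsilane 4 attacks aldehyde 8 through its terminal carbon and the resulting homoallylic alcohol 9 is dehydrated through mesylate 10. An olefination of 8 with an allylic phosphonate was set aside: it would need a dianion next to the acidic malonate hydrogen, and the attack would have to occur at the carbon next to a tert-alkyl group. The allylsilane bonds through its unhindered end by design.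

**4 from 1 and 2, through 3.** The C-7–C-8 bond is cut: conjugate addition of the alkenylmagnesium 3, made from 2, to the alkylidene malonate 1 builds the quaternary C-7 with the malonate already attached.

**8 from 7, and 7 from 5 and 6.** The tether is cut at C-14–C-3: cross-metathesis of 5 with acrylamide 6, then hydrogenation, adds C-3 and C-2 as a Weinreb amide.

## Roads not taken

**Alternative 1:** The cut is the C-5–C-7 bond, made last inside the cage. A strong Brønsted acid would protonate the exocyclic isopropylidene group of the bridged triketone A1 at C-8, and the enol carbon C-5 would capture the tertiary cation at C-7, closing the cyclohexanone ring to give A2. Its merit is real: the most crowded bond is made intramolecularly, and C-8 cannot come out wrong because only one protonation face lets the ring close. On that point it is better than the chosen plan, which depends on facial selectivity in a hydrogenation. Its weakness is what comes after. A2 has hydrogen at both C-1 and C-5, and geranyl cannot be present during the acid step. Both groups would have to be put onto bridgehead carbons of a non-enolisable triketone by bridgehead metalation, C-5 being next to the quaternary C-7. The chosen plan brings both groups in while C-1 and C-5 are still ordinary enolate carbons. Absolute configuration is no better solved in Alternative 1.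

**Alternative 2:** The cut is at C-11, whose bonds to C-3 and C-12 would be made in one three-component reaction. Phloroglucinol A3 and aldehyde A4 would condense to an ortho-quinone methide, and the prenylboronic ester A5, exchanged onto a chiral 3,3'-dihalogenated biaryl diol, would deliver its tertiary carbon to the methide carbon to give A6. This road is better than the chosen plan in the respect that matters most for a single enantiomer: C-11 is set by a catalytic asymmetric reaction of a known type, from cheap material that already holds C-1 to C-6. Against it, A6 is far from the cage. The cyclopentane must still be closed onto the substituted ring carbon with dearomatisation, C-1 and C-5 must each be made quaternary on a phloroglucinol-type enolate where C- versus O-selectivity is poor, and both seven-membered rings remain. The chosen plan pays for its missing enantiocontrol with a resolution that discards half of the final material. In return, one step assembles both carbocycles with every skeletal carbon in place, and five steps lead from there to the racemate.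

**Alternative 3:** The cut is the C-3–C-11 bond. A secondary-amine catalyst would convert the (E)-enal of A7 into an iminium ion, and the alkyl-bearing ring carbon would attack it (5-exo-trig), giving the spiro triketone aldehyde A8. The merit is that the same bond as in the chosen key step would be formed enantioselectively, together with the spiro centre. The weak points are two. Attack at the substituted ring carbon must beat attack of the neighbouring unsubstituted carbon, which would give a six-membered ring and keep the aromatic ring. And A8 still lacks the C-1–C-9 bond, the C-7 bridge and both quaternary centres C-1 and C-5, all to be built on an enolised triketone. On absolute control Alternative 3 is ahead; on convergence the chosen plan is ahead, since its key step also closes the seven-membered ring and carries the C-5 arm with it.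

Key step: step 8

Remark: compounds 17 to 23 are racemic and are drawn as the enantiomer that leads to 24; in 17, 18, 20 and 21 the ketone α-carbon C-3 is drawn trans-fused, its epimer is carried along, and both converge in step 11.

## Steps

Step 1
Reactants: 1 dimethyl 2-(propan-2-ylidene)propanedioate; 2 2-bromo-3-(trimethylsilyl)prop-1-ene
Product: 4 dimethyl 2-{2-methyl-3-[(trimethylsilyl)methyl]but-3-en-2-yl}propanedioate, via alkenylmagnesium bromide 3 (not isolated)
Conditions: Mg, THF, 40 °C; then CuI (10 mol%), 1, THF, −30 → 0 °C; aq. NH4Cl
Reagents that add atoms: none
Why: Copper-catalysed conjugate addition of an alkenyl Grignard reagent to an alkylidene malonate; the same addition of vinyl and isopropenyl Grignard reagents to isopropylidene malonates is standard and builds the quaternary C-7 with the malonate attached.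

Step 2
Reactants: 5 2,2-dimethylpent-4-enal; 6 N-methoxy-N-methylprop-2-enamide
Product: 7 (2E)-N-methoxy-N,5,5-trimethyl-6-oxohex-2-enamide
Conditions: second-generation Hoveyda–Grubbs catalyst [(H2IMes)Cl2Ru=CH(C6H4-2-OiPr)] (3 mol%), CH2Cl2, 40 °C
Reagents that add atoms: none
Why: Olefin cross-metathesis of a terminal alkene with an acrylamide, which is (E)-selective and tolerates the hindered aldehyde; loss of ethene drives it.

Step 3
Reactants: 7 (2E)-N-methoxy-N,5,5-trimethyl-6-oxohex-2-enamide
Product: 8 N-methoxy-N,5,5-trimethyl-6-oxohexanamide
Conditions: H2 (1 atm), Pd/C (10% Pd on carbon), EtOAc, 25 °C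
Reagents that add atoms: none
Why: Catalytic hydrogenation of a conjugated alkene; the neopentyl aldehyde and the N–O bond are not reduced at atmospheric pressure.

Step 4
Reactants: 4 dimethyl 2-{2-methyl-3-[(trimethylsilyl)methyl]but-3-en-2-yl}propanedioate; 8 N-methoxy-N,5,5-trimethyl-6-oxohexanamide
Product: 9 dimethyl 2-{5-hydroxy-10-[methoxy(methyl)amino]-2,6,6-trimethyl-3-methylidene-10-oxodecan-2-yl}propanedioate (racemic)
Conditions: TiCl4 (2.2 equiv), CH2Cl2, −78 °C; aq. NaHCO3
Reagents that add atoms: none
Why: Hosomi–Sakurai allylation: the 2-substituted allylsilane attacks the TiCl4-activated aldehyde through its unhindered terminal carbon with allyl transposition, forming C-10–C-11 and the exocyclic methylene C-9; the carbinol centre is racemic and is destroyed in step 5.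

Step 5
Reactants: 9 dimethyl 2-{5-hydroxy-10-[methoxy(methyl)amino]-2,6,6-trimethyl-3-methylidene-10-oxodecan-2-yl}propanedioate
Product: 11 dimethyl 2-{(4E)-10-[methoxy(methyl)amino]-2,6,6-trimethyl-3-methylidene-10-oxodec-4-en-2-yl}propanedioate, via mesylate 10 (not isolated)
Conditions: MsCl, Et3N, CH2Cl2, 0 °C; then DBU, toluene, 90 °C
Reagents that add atoms: none
Why: Mesylation and base-induced 1,2-elimination (E2): the only β-hydrogens are on the allylic CH2 since the other neighbour is quaternary, so only the conjugated diene can form, and the anti-periplanar transition state with the two large groups anti gives the (E)-alkene; the neopentyl position resists substitution, including by the malonate carbon.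

Step 6
Reactants: 11 dimethyl 2-{(4E)-10-[methoxy(methyl)amino]-2,6,6-trimethyl-3-methylidene-10-oxodec-4-en-2-yl}propanedioate; 12 2-methylpropanoyl chloride
Product: 14 dimethyl 2-{1-[(tert-butyldimethylsilyl)oxy]-2-methylprop-1-en-1-yl}-2-{(4E)-10-[methoxy(methyl)amino]-2,6,6-trimethyl-3-methylidene-10-oxodec-4-en-2-yl}propanedioate, via acylmalonate 13 (not isolated)
Conditions: NaH, THF, 0 °C, then 12, 0 → 25 °C; solvent exchange to CH2Cl2; Et3N, t-BuMe2SiOTf, 0 → 25 °C
Reagents that add atoms: tert-butyldimethylsilyl trifluoromethanesulfonate, CC(C)(C)[Si](C)(C)OS(=O)(=O)C(F)(F)F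
Why: C-acylation of the sodium enolate of a substituted malonate with an acid chloride, then soft enolisation (silyl triflate and amine) of the only ketone in the molecule to its silyl enol ether; the mask keeps C-5 from acting as a doubly stabilised leaving group in steps 10 and 11 and removes the acidic malonate hydrogen.

Step 7
Reactants: 14 dimethyl 2-{1-[(tert-butyldimethylsilyl)oxy]-2-methylprop-1-en-1-yl}-2-{(4E)-10-[methoxy(methyl)amino]-2,6,6-trimethyl-3-methylidene-10-oxodec-4-en-2-yl}propanedioate
Product: 15 dimethyl 2-{1-[(tert-butyldimethylsilyl)oxy]-2-methylprop-1-en-1-yl}-2-[(4E)-11-chloro-2,6,6-trimethyl-3-methylidene-10-oxoundec-4-en-2-yl]propanedioate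
Conditions: ICH2Cl (1.5 equiv), MeLi·LiBr (1.4 equiv), THF, −78 °C; AcOH
Reagents that add atoms: chloroiodomethane, ClCI
Why: Addition of chloromethyllithium (carbenoid from iodine–lithium exchange) to a Weinreb amide gives a chelated tetrahedral intermediate that releases the chloromethyl ketone only on work-up; the two esters on the fully substituted, neopentyl-flanked C-5 are not attacked at −78 °C.

Step 8
Reactants: 15 dimethyl 2-{1-[(tert-butyldimethylsilyl)oxy]-2-methylprop-1-en-1-yl}-2-[(4E)-11-chloro-2,6,6-trimethyl-3-methylidene-10-oxoundec-4-en-2-yl]propanedioate
Product: 17 dimethyl 2-{1-[(tert-butyldimethylsilyl)oxy]-2-methylprop-1-en-1-yl}-2-{2-[rac-(3aS,8aR)-3,3-dimethyl-8-oxo-1,2,3,3a,6,7,8,8a-octahydroazulen-5-yl]propan-2-yl}propanedioate, via oxyallyl cation 16 (not isolated)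
Conditions: Et3N (3 equiv), CF3CH2OH (0.02 M), 25 → 50 °C
Reagents that add atoms: none
Why: Triethylamine enolises 15 toward the tether carbon C-3, and the chloromethyl enol ionises in the strongly ionising, weakly nucleophilic solvent to the 2-oxidoallyl cation 16. The closest known reaction type is the intramolecular (4+3) cycloaddition of oxyallyl cations, generated from α-halo ketones by an amine base in a fluorinated alcohol, with butadienes on a three-atom tether, which gives five–seven-fused cycloheptenones. The cyclopentane closes when the substituted terminus C-3 bonds to the diene terminus C-11 through the three-carbon tether (5-exo mode). The seven-membered ring closes when the CH2 terminus C-1 bonds to the diene CH2 C-9, in one step or by way of an allyl cation stabilised by the tert-alkyl group on its central carbon. C-11 is formed by attack on either enantiotopic diene face with equal probability, so 17 is racemic and the absolute configuration is supplied in step 13. C-3 is set relative to C-11 by the compact or extended transition state, but as an enolisable α-carbon it needs no control and is replaced in step 11. What the step needs is rate against capture of 16 by the solvent and against Favorskii collapse: the (E)-geometry puts the tether on the outer diene position, the tert-alkyl group on C-8 favours the s-cis conformer, the gem-dimethyl group at C-12 favours folding, and dilution suppresses bimolecular paths. Regiochemistry is fixed by the tether, and the masked C-5 arm has no acidic hydrogen that could be alkylated by the chloromethyl ketone.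

Step 9
Reactants: 17 dimethyl 2-{1-[(tert-butyldimethylsilyl)oxy]-2-methylprop-1-en-1-yl}-2-{2-[rac-(3aS,8aR)-3,3-dimethyl-8-oxo-1,2,3,3a,6,7,8,8a-octahydroazulen-5-yl]propan-2-yl}propanedioate
Product: 18 dimethyl 2-{1-[(tert-butyldimethylsilyl)oxy]-2-methylprop-1-en-1-yl}-2-{2-[rac-(3aS,5S,8aR)-3,3-dimethyl-8-oxodecahydroazulen-5-yl]propan-2-yl}propanedioate
Conditions: H2 (4 bar), Pd/C (10% Pd on carbon), EtOAc, 25 °C
Reagents that add atoms: none
Why: Heterogeneous catalytic hydrogenation with syn addition from the alkene face opposite the gem-dimethyl carbon C-12 on the allylic carbon C-11, which places H-8 cis to H-11 and the C-7 arm cis to C-12, the relation the cage requires; the tetrasubstituted, shielded silyl enol ether should not be reduced.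

Step 10
Reactants: 18 dimethyl 2-{1-[(tert-butyldimethylsilyl)oxy]-2-methylprop-1-en-1-yl}-2-{2-[rac-(3aS,5S,8aR)-3,3-dimethyl-8-oxodecahydroazulen-5-yl]propan-2-yl}propanedioate; 19 (2E)-1-bromo-3,7-dimethylocta-2,6-diene (geranyl bromide)
Product: 21 racemic C-1-geranyl bridged diketone ester (C-1 bonded to C-6; C-5 carries CO2Me on the inner face, toward C-3, and the silyl enol ether on the outer face), via bridged β-diketone 20 (not isolated)
Conditions: KN(SiMe3)2 (1.05 equiv), THF, −78 → 0 °C; then 19, 0 → 25 °C
Reagents that add atoms: none
Why: Intramolecular Claisen condensation followed by C-alkylation in the same flask, as in Dieckmann–alkylation sequences: the kinetic enolate at the C-1 methylene closes a six-membered ring onto one ester, and the methoxide released is consumed by deprotonating the new β-diketone, which drives the closure. The slimmer CO2Me group is expected to take the crowded inner site on C-5 and the bulky silyloxyalkenyl group the outer one. The enolate, at a bridgehead of a bicyclo[4.3.1]decane, is alkylated at carbon by geranyl bromide in an SN2 reaction that keeps the (E)-alkene, and C-1 can only take the configuration the bicycle allows.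

Step 11
Reactants: 21 racemic C-1-geranyl bridged diketone ester
Product: 22 racemic cage triketone with C-5 bearing the 1-[(tert-butyldimethylsilyl)oxy]-2-methylprop-1-en-1-yl group
Conditions: LiN(iPr)2 (1.1 equiv), THF, −78 → −20 °C; AcOH, −78 °C
Reagents that add atoms: none
Why: Intramolecular Claisen condensation of a ketone lithium enolate with an ester: C-3 is the only enolisable ring carbon, the ester is held over it by the bicycle, and closure of the six-membered trione ring creates the spiro centre in the only possible configuration. Because C-5 carries no free ketone, the tetrahedral intermediate loses methoxide and not C-5; low temperature and a cold acid quench keep lithium methoxide from re-opening the cage.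

Step 12
Reactants: 22 racemic cage triketone with masked acyl group
Product: 23 racemic target (24 and its enantiomer)
Conditions: HF·pyridine, THF, 0 → 25 °C
Reagents that add atoms: none
Why: Fluoride-mediated protodesilylation of a silyl enol ether to the ketone under non-basic, non-nucleophilic conditions, which spare the non-enolisable triketone and the geranyl alkenes.

Step 13
Reactants: 23 racemic target
Product: 24 target, (1R,3S,5S,8R,11R)-enantiomer
Conditions: preparative HPLC on amylose tris(3,5-dimethylphenylcarbamate)-coated silica, hexane/i-PrOH
Reagents that add atoms: none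
Why: Chromatographic resolution on a polysaccharide chiral stationary phase, the routine way to separate enantiomers of cage ketones of this family; 23 is a single rigid diastereomer, so two bands are expected, and the absolute configuration of the collected one is to be assigned by comparison of chiroptical data with the natural product or by anomalous-dispersion crystallography.

## Compound list

1 | dimethyl 2-(propan-2-ylidene)propanedioate | COC(=O)C(=C(C)C)C(=O)OC | starting material
2 | 2-bromo-3-(trimethylsilyl)prop-1-ene | C=C(Br)C[Si](C)(C)C | starting material
3 | [3-(trimethylsilyl)prop-1-en-2-yl]magnesium bromide | C=C([Mg]Br)C[Si](C)(C)C | intermediate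
4 | dimethyl 2-{2-methyl-3-[(trimethylsilyl)methyl]but-3-en-2-yl}propanedioate | COC(=O)C(C(=O)OC)C(C)(C)C(=C)C[Si](C)(C)C | intermediate
5 | 2,2-dimethylpent-4-enal | C=CCC(C)(C)C=O | starting material
6 | N-methoxy-N-methylprop-2-enamide | C=CC(=O)N(C)OC | starting material
7 | (2E)-N-methoxy-N,5,5-trimethyl-6-oxohex-2-enamide | O=CC(C)(C)C/C=C/C(=O)N(C)OC | intermediate
8 | N-methoxy-N,5,5-trimethyl-6-oxohexanamide | O=CC(C)(C)CCCC(=O)N(C)OC | intermediate
9 | dimethyl 2-{5-hydroxy-10-[methoxy(methyl)amino]-2,6,6-trimethyl-3-methylidene-10-oxodecan-2-yl}propanedioate (racemic) | COC(=O)C(C(=O)OC)C(C)(C)C(=C)CC(O)C(C)(C)CCCC(=O)N(C)OC | intermediate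
10 | methanesulfonate of 9 | COC(=O)C(C(=O)OC)C(C)(C)C(=C)CC(OS(C)(=O)=O)C(C)(C)CCCC(=O)N(C)OC | intermediate
11 | dimethyl 2-{(4E)-10-[methoxy(methyl)amino]-2,6,6-trimethyl-3-methylidene-10-oxodec-4-en-2-yl}propanedioate | COC(=O)C(C(=O)OC)C(C)(C)C(=C)/C=C/C(C)(C)CCCC(=O)N(C)OC | intermediate
12 | 2-methylpropanoyl chloride (isobutyryl chloride) | CC(C)C(=O)Cl | starting material
13 | dimethyl 2-{(4E)-10-[methoxy(methyl)amino]-2,6,6-trimethyl-3-methylidene-10-oxodec-4-en-2-yl}-2-(2-methylpropanoyl)propanedioate | COC(=O)C(C(=O)OC)(C(=O)C(C)C)C(C)(C)C(=C)/C=C/C(C)(C)CCCC(=O)N(C)OC | intermediate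
14 | dimethyl 2-{1-[(tert-butyldimethylsilyl)oxy]-2-methylprop-1-en-1-yl}-2-{(4E)-10-[methoxy(methyl)amino]-2,6,6-trimethyl-3-methylidene-10-oxodec-4-en-2-yl}propanedioate | COC(=O)C(C(=O)OC)(C(O[Si](C)(C)C(C)(C)C)=C(C)C)C(C)(C)C(=C)/C=C/C(C)(C)CCCC(=O)N(C)OC | intermediate
15 | dimethyl 2-{1-[(tert-butyldimethylsilyl)oxy]-2-methylprop-1-en-1-yl}-2-[(4E)-11-chloro-2,6,6-trimethyl-3-methylidene-10-oxoundec-4-en-2-yl]propanedioate | COC(=O)C(C(=O)OC)(C(O[Si](C)(C)C(C)(C)C)=C(C)C)C(C)(C)C(=C)/C=C/C(C)(C)CCCC(=O)CCl | intermediate
16 | 2-oxidoallyl cation derived from 15 (C-1 cationic CH2, C-2 oxido, C-3 tether terminus) | COC(=O)C(C(=O)OC)(C(O[Si](C)(C)C(C)(C)C)=C(C)C)C(C)(C)C(=C)/C=C/C(C)(C)CCC=C([O-])[CH2+] | intermediate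
17 | dimethyl 2-{1-[(tert-butyldimethylsilyl)oxy]-2-methylprop-1-en-1-yl}-2-{2-[rac-(3aS,8aR)-3,3-dimethyl-8-oxo-1,2,3,3a,6,7,8,8a-octahydroazulen-5-yl]propan-2-yl}propanedioate (trans-fused epimer drawn) | C1CC(C(C)(C)C(C(=O)OC)(C(=O)OC)C(O[Si](C)(C)C(C)(C)C)=C(C)C)=C[C@@H]2C(C)(C)CC[C@H]2C1=O | intermediate
18 | dimethyl 2-{1-[(tert-butyldimethylsilyl)oxy]-2-methylprop-1-en-1-yl}-2-{2-[rac-(3aS,5S,8aR)-3,3-dimethyl-8-oxodecahydroazulen-5-yl]propan-2-yl}propanedioate (H-5 cis to H-3a) | C1C[C@H](C(C)(C)C(C(=O)OC)(C(=O)OC)C(O[Si](C)(C)C(C)(C)C)=C(C)C)C[C@@H]2C(C)(C)CC[C@H]2C1=O | intermediate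
19 | (2E)-1-bromo-3,7-dimethylocta-2,6-diene (geranyl bromide) | CC(C)=CCC/C(C)=C/CBr | starting material
20 | racemic bridged β-diketone: C-1 (H) bonded to C-6; C-5 with CO2Me inner and silyloxyalkenyl outer; formed as its potassium enolate | [C@H]12C[C@H](C(C)(C)[C@](C(=O)OC)(C(O[Si](C)(C)C(C)(C)C)=C(C)C)C1=O)C[C@@H]3C(C)(C)CC[C@H]3C2=O | intermediate
21 | racemic C-1-geranyl bridged diketone ester (20 with (E)-geranyl on C-1) | CC(C)=CCC/C(C)=C/C[C@]12C[C@H](C(C)(C)[C@](C(=O)OC)(C(O[Si](C)(C)C(C)(C)C)=C(C)C)C1=O)C[C@@H]3C(C)(C)CC[C@H]3C2=O | intermediate
22 | racemic cage triketone with C-5 bearing 1-[(tert-butyldimethylsilyl)oxy]-2-methylprop-1-en-1-yl | CC(C)=CCC/C(C)=C/C[C@@]12C[C@H]3C[C@@H]4C(C)(C)CC[C@]4(C1=O)C(=O)[C@@](C(O[Si](C)(C)C(C)(C)C)=C(C)C)(C2=O)C3(C)C | intermediate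
23 | racemic target (one enantiomer drawn) | CC(C)=CCC/C(C)=C/C[C@@]12C[C@H]3C[C@@H]4C(C)(C)CC[C@]4(C1=O)C(=O)[C@@](C(=O)C(C)C)(C2=O)C3(C)C | intermediate
24 | CNP0313870.1: (1R,3S,5S,8R,11R)-cage triketone, C-1 (E)-geranyl, C-5 2-methylpropanoyl, gem-dimethyl at C-7 and C-12 (target numbering) | CC(C)=CCC/C(C)=C/C[C@@]12C[C@H]3C[C@@H]4C(C)(C)CC[C@]4(C1=O)C(=O)[C@@](C(=O)C(C)C)(C2=O)C3(C)C | target

Total step count: 13. Longest linear sequence: 12 steps (steps 2 to 13, from 5).

## Steps least certain to work

**Step 8 (key step).** Capture of the oxyallyl cation by trifluoroethanol, or ring contraction through a cyclopropanone, may outrun the cycloaddition if ionisation is slow or the diene rests in its s-trans form; a slow reaction also exposes the silyl enol ether to the protic medium for longer. Fallback, from 14 back to 17: dichloromethyllithium (from CH2Cl2 and LiN(iPr)2) is added to Weinreb amide 14 to give the dichloromethyl ketone F1. With Et3N in CF3CH2OH this ionises more readily, to a chlorine-stabilised oxyallyl cation that undergoes the same closure and gives the 7-chloro cycloadduct F2. Zinc in NH4Cl-buffered methanol removes the chlorine and returns 17.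

**Step 6.** Acylation of the sodium enolate may go to oxygen, or stall, because C-5 is flanked by the quaternary C-7. Fallback, from 11 back to 14: the sodium enolate of 11 is added to dimethylketene. Addition at the central carbon of this linear electrophile forms the C-5–acyl bond and gives the enolate of the isopropyl ketone directly, which is silylated in the flask with t-BuMe2SiCl to give 14. No new compound is made (F0).

**Step 9.** Facial selectivity may be poor, or the hindered trisubstituted alkene may not take up hydrogen on the catalyst surface. Fallback, from 17 back to 18: hydrogen-atom-transfer hydrogenation with Mn(dpm)3, PhSiH3 and t-BuOOH in i-PrOH. This stepwise radical path tolerates hindrance, and the C-8 radical is quenched toward the more stable isomer, in which the C-7 arm and C-12 are both pseudo-equatorial (cis) on the seven-membered ring, the isomer needed. The tetrasubstituted silyl enol ether accepts hydrogen atoms more slowly. No new compound is made (F0).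

**Step 10.** Ring closure may occur through the other ester group, leaving the surviving ester pointing away from C-3, or from the ring-fusion enolate; geranylation may also go to oxygen. Fallback, from 18 back to 22: geranyl goes on first. LiN(iPr)2 deprotonates the C-1 methylene of 18, which has no other acidic hydrogen, and geranyl bromide 19 gives the C-1-geranyl ketone F3. Excess LiN(iPr)2 then closes both rings in one operation, either α-carbon being free to start, and gives 22.

**Step 11.** The closure may reverse: lithium methoxide can re-open the strained, non-enolisable β-diketone, and the reaction has no thermodynamic sink. Fallback, from 21 back to 22: Me3SiOTf and Et3N convert 21 into the trimethylsilyl enol ether F4, C-3 being the only enolisable carbon. A catalytic amount of anhydrous fluoride (Bu4N+ Ph3SiF2−) starts the acylation, and each methoxide expelled is captured by the next molecule of F4 as MeOSiMe3. The closure is then driven by Si–O bond formation and no free alkoxide meets the cage.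

## Further compounds

F1 | step 8 | dimethyl 2-{1-[(tert-butyldimethylsilyl)oxy]-2-methylprop-1-en-1-yl}-2-[(4E)-11,11-dichloro-2,6,6-trimethyl-3-methylidene-10-oxoundec-4-en-2-yl]propanedioate | COC(=O)C(C(=O)OC)(C(O[Si](C)(C)C(C)(C)C)=C(C)C)C(C)(C)C(=C)/C=C/C(C)(C)CCCC(=O)C(Cl)Cl
F2 | step 8 | 7-chloro derivative of 17 (racemic, mixture at C-7 of the azulene) | ClC1CC(C(C)(C)C(C(=O)OC)(C(=O)OC)C(O[Si](C)(C)C(C)(C)C)=C(C)C)=C[C@@H]2C(C)(C)CC[C@H]2C1=O
F0 | step 6 | none | none
F0 | step 9 | none | none
F3 | step 10 | 18 with (E)-geranyl on the ketone methylene carbon C-1 (racemic, mixture at C-1) | CC(C)=CCC/C(C)=C/CC1C[C@H](C(C)(C)C(C(=O)OC)(C(=O)OC)C(O[Si](C)(C)C(C)(C)C)=C(C)C)C[C@@H]2C(C)(C)CC[C@H]2C1=O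
F4 | step 11 | trimethylsilyl enol ether of 21 at C-2/C-3 (racemic) | CC(C)=CCC/C(C)=C/C[C@]12C[C@H](C(C)(C)[C@](C(=O)OC)(C(O[Si](C)(C)C(C)(C)C)=C(C)C)C1=O)C[C@@H]3C(C)(C)CCC3=C2O[Si](C)(C)C
A1 | alternative 1 | bridged triketone with exocyclic isopropylidene at C-8 | CC(C)=C1C[C@H]2C(=O)CC(=O)[C@@]3(C2=O)CCC(C)(C)[C@H]3C1
A2 | alternative 1 | cage triketone lacking the geranyl and 2-methylpropanoyl groups | [C@@H]12C[C@H]3C[C@@H]4C(C)(C)CC[C@]4(C1=O)C(=O)[C@@H](C2=O)C3(C)C
A3 | alternative 2 | benzene-1,3,5-triol (phloroglucinol) | Oc1cc(O)cc(O)c1
A4 | alternative 2 | methyl 4-oxobutanoate | COC(=O)CCC=O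
A5 | alternative 2 | 4,4,5,5-tetramethyl-2-(3-methylbut-2-en-1-yl)-1,3,2-dioxaborolane | CC(C)=CCB1OC(C)(C)C(C)(C)O1
A6 | alternative 2 | benzylic reverse-prenyl adduct | Oc1cc(O)c([C@H](CCC(=O)OC)C(C)(C)C=C)c(O)c1
A7 | alternative 3 | (2E)-4,4-dimethyl-6-(2,4,6-trihydroxyphenyl)hex-2-enal | O=C/C=C/C(C)(C)CCc1c(O)cc(O)cc1O
A8 | alternative 3 | spiro triketone aldehyde | O=CC[C@@H]1C(C)(C)CCC12C(=O)CC(=O)CC2=O
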